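**Retrosynthetic overview**
1. Cyclointegrin ⇐ hydrogenolysis of two benzyl ethers ⇐ shift of an exocyclic C3=CH bond into ring C ⇐ oxocine-bridged 3-alkylidene flavanone.
2. Key disconnection: the C2–C1' bond and the CH2–C(CH3)2 bond are cut together. Forward, a one-flask formal [4+4] annulation joins 5-(benzyloxy)-7-methoxy-3-vinylchromone (C2, C3, CH=CH2) with a ring B aryl bromide whose ortho oxygen carries a 2-(pivaloyloxy)prop-2-yl group (aryl anion at C1' plus latent oxocarbenium ion at the O-bound C(CH3)2 carbon).
3. Enabling feature: C2 of ring C is the β-carbon of the chromone enone and takes the aryl nucleophile. The vinyl group on C3 turns the resulting enolate into a dienol ether O–C4=C3–CH=CH2 whose terminal CH2 is the γ-nucleophile. C1' and the ether carbon are 1,4-related across C2'–O, so the second bond closes the eight-membered ring C2–C3–CH–CH2–C(CH3)2–O–C2'–C1'.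
4. Order of rings: rings A and B are bought; ring C by iodine-induced cyclisation of an enaminone; the oxocine ring in the key step; ring C is rearomatised afterwards.
5. Fragments: the chromone in 3 steps from 2',6'-dihydroxy-4'-methoxyacetophenone; the aryl bromide in 4 steps from 3-(benzyloxy)phenol.

Key step: step 8

Remark: flavone numbering is used (rings A, B, C; C2, C3, C1', C2'); the target is achiral, and the one stereocentre met on the way (C2 of the key-step product) is carried as the racemate and removed one step later.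

**Route**

Step 1
Reactants: 1 1-(2,6-dihydroxy-4-methoxyphenyl)ethan-1-one
Product: 2 1-[2-(benzyloxy)-6-hydroxy-4-methoxyphenyl]ethan-1-one
Conditions: BnBr (1.05 equiv), K2CO3, acetone, reflux
Reagents that add atoms: benzyl bromide, BrCc1ccccc1
Why: Williamson ether synthesis on two equivalent hydroxyls should stop at the monoether, because the remaining hydroxyl is held in a hydrogen bond to the ketone.

Step 2
Reactants: 2 1-[2-(benzyloxy)-6-hydroxy-4-methoxyphenyl]ethan-1-one
Product: 4 5-(benzyloxy)-3-iodo-7-methoxy-4H-chromen-4-one, via enaminone 3 (not isolated)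
Conditions: DMF-DMA, toluene, 95 °C; then I2, CHCl3, rt
Reagents that add atoms: N,N-dimethylformamide dimethyl acetal, COC(OC)N(C)C; iodine, II
Why: Condensation of the methyl ketone with the amide acetal gives the ortho-hydroxyaryl enaminone, and iodine-induced cyclisation with loss of dimethylamine is an established route to 3-iodochromones.

Step 3
Reactants: 4 5-(benzyloxy)-3-iodo-7-methoxy-4H-chromen-4-one
Product: 5 5-(benzyloxy)-3-ethenyl-7-methoxy-4H-chromen-4-one
Conditions: tributyl(vinyl)stannane, Pd(PPh3)4 (5 mol %), toluene, 100 °C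
Reagents that add atoms: tributyl(vinyl)stannane, C=C[Sn](CCCC)(CCCC)CCCC
Why: Stille cross-coupling of the 3-iodochromone runs under neutral conditions and should spare the base-sensitive pyranone.

Step 4
Reactants: 6 3-(benzyloxy)phenol
Product: 7 3-(benzyloxy)phenyl acetate
Conditions: Ac2O, pyridine, DMAP (cat.), CH2Cl2, rt
Reagents that add atoms: acetic anhydride, CC(=O)OC(C)=O
Why: O-acylation of the phenol supplies the carbon that becomes the ether carbon and makes the acyloxy group a weaker director than the benzyloxy group.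

Step 5
Reactants: 7 3-(benzyloxy)phenyl acetate
Product: 8 5-(benzyloxy)-2-bromophenyl acetate
Conditions: NBS, MeCN, 0 °C to rt
Reagents that add atoms: N-bromosuccinimide, O=C1CCC(=O)N1Br
Why: Electrophilic aromatic bromination should go para to the benzyloxy group, the strongest donor, which is the position ortho to the acetate.

Step 6
Reactants: 8 5-(benzyloxy)-2-bromophenyl acetate
Product: 9 4-(benzyloxy)-1-bromo-2-(prop-1-en-2-yloxy)benzene
Conditions: Cp2TiMe2, toluene, 65 °C, dark; filtration through basic alumina
Reagents that add atoms: dimethyltitanocene Cp2TiMe2, [CH3-].[CH3-].[Ti+4].c1cc[cH-]c1.c1cc[cH-]c1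
Why: Petasis methylenation of the aryl ester carbonyl gives the aryl isopropenyl ether and tolerates the aryl bromide and the benzyl ether.

Step 7
Reactants: 9 4-(benzyloxy)-1-bromo-2-(prop-1-en-2-yloxy)benzene
Product: 10 2-[5-(benzyloxy)-2-bromophenoxy]propan-2-yl 2,2-dimethylpropanoate
Conditions: pivalic acid (3 equiv), PPTS (1 mol %), CH2Cl2, 0 °C; Et3N quench
Reagents that add atoms: pivalic acid, CC(C)(C)C(=O)O
Why: Acid-catalysed Markovnikov addition of a carboxylic acid to an enol ether gives the α-acyloxy ketal, a latent oxocarbenium ion that is inert to organometallic reagents at low temperature.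

Step 8
Reactants: 10 2-[5-(benzyloxy)-2-bromophenoxy]propan-2-yl 2,2-dimethylpropanoate; 5 5-(benzyloxy)-3-ethenyl-7-methoxy-4H-chromen-4-one
Product: 14 racemic (E)-3-alkylidene flavanone bridged by the dimethyloxocine ring, via aryllithium 11 (not isolated), via arylmagnesium bromide 12 (not isolated), via trimethylsilyl dienol ether 13 (not isolated)
Conditions: n-BuLi, THF, −100 °C; MgBr2·OEt2, −78 °C; 5, CuBr·SMe2 (10 mol %), TMSCl, −78 °C; then TMSOTf (20 mol %), CH2Cl2, −78 to −40 °C; Et3N, NaHCO3 aq
Reagents that add atoms: none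
Why: Proposed new method: bromine–lithium exchange on 10 and transmetallation give aryl Grignard 12, which under monovalent copper catalysis and TMSCl adds 1,4 to C2 of 5, the β-carbon of the chromone enone and its only Michael position, so that the C2–C1' bond forms and the enolate is trapped as the cross-conjugated trimethylsilyl dienol ether 13 (O–C4=C3–CH=CH2). Catalytic TMSOTf then silylates the pivalate carbonyl, pivalate leaves (aryloxy is the better donor and the poorer leaving group, so only the 2-aryloxyprop-2-yl oxocarbenium ion can form) and the terminal CH2 of 13, its γ-carbon, attacks the cation, which forms the CH2–C(CH3)2 bond, releases the ketone and returns TMSOTf. The closest known reaction types are the copper-catalysed conjugate addition of aryl Grignard reagents to chromones with silyl trapping and the Lewis acid-mediated intramolecular vinylogous Mukaiyama addition of silyl dienol ethers to acetal- or α-acyloxy ether-derived oxocarbenium ions, which is known to close eight-membered rings; their one-flask union as a formal [4+4] annulation with a ketone-derived aryloxycarbenium ion is new. The oxocine ring closes by an 8-endo attack on the C=O+ bond (oxygen inside the ring) through the γ-terminus of the dienol ether (enol-endo). The only new stereocentre, C2, forms as the racemate and is removed in step 9, and the C3=CH bond can only be E because C2 and the ring CH2 must be cis on it within the eight-membered ring. The step needs aryl transfer before ionisation, secured by keeping strong Lewis acid out until 5 is consumed at −78 °C, and γ- over α-alkylation, secured by the fully substituted C3 (α-attack would join two quaternary carbons in a six-membered ring) and by the pseudo-axial 2-aryl group that holds the cation above the vinyl terminus.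

Step 9
Reactants: 14 racemic (E)-3-alkylidene flavanone bridged by the dimethyloxocine ring
Product: 15 5,4'-di-O-benzylcyclointegrin
Conditions: RhCl3·3H2O (10 mol %), EtOH/CHCl3, 70 °C
Reagents that add atoms: none
Why: Rhodium hydride-mediated alkene isomerisation (1,3-hydrogen shift from C2 to the exocyclic CH) should move the double bond into ring C, driven by formation of the aromatic 4-pyranone as known for 3-alkylidene chroman-4-ones, and removes the C2 stereocentre.

Step 10
Reactants: 15 5,4'-di-O-benzylcyclointegrin
Product: 16 cyclointegrin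
Conditions: H2 (1 atm), Pd/C, EtOAc/MeOH, rt
Reagents that add atoms: none
Why: Hydrogenolysis over Pd/C should cleave both benzyl ethers while the tetrasubstituted pyranone double bond and the tertiary alkyl aryl ether stay intact.

**Compound list**
1 | 1-(2,6-dihydroxy-4-methoxyphenyl)ethan-1-one | CC(=O)c1c(O)cc(OC)cc1O | starting material
2 | 1-[2-(benzyloxy)-6-hydroxy-4-methoxyphenyl]ethan-1-one | CC(=O)c1c(O)cc(OC)cc1OCc1ccccc1 | intermediate
3 | (E)-1-[2-(benzyloxy)-6-hydroxy-4-methoxyphenyl]-3-(dimethylamino)prop-2-en-1-one | CN(C)/C=C/C(=O)c1c(O)cc(OC)cc1OCc1ccccc1 | intermediate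
4 | 5-(benzyloxy)-3-iodo-7-methoxy-4H-chromen-4-one | COc1cc(OCc2ccccc2)c2c(=O)c(I)coc2c1 | intermediate
5 | 5-(benzyloxy)-3-ethenyl-7-methoxy-4H-chromen-4-one | COc1cc(OCc2ccccc2)c2c(=O)c(C=C)coc2c1 | intermediate
6 | 3-(benzyloxy)phenol | Oc1cccc(OCc2ccccc2)c1 | starting material
7 | 3-(benzyloxy)phenyl acetate | CC(=O)Oc1cccc(OCc2ccccc2)c1 | intermediate
8 | 5-(benzyloxy)-2-bromophenyl acetate | CC(=O)Oc1cc(OCc2ccccc2)ccc1Br | intermediate
9 | 4-(benzyloxy)-1-bromo-2-(prop-1-en-2-yloxy)benzene | CC(=C)Oc1cc(OCc2ccccc2)ccc1Br | intermediate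
10 | 2-[5-(benzyloxy)-2-bromophenoxy]propan-2-yl 2,2-dimethylpropanoate | CC(C)(C)C(=O)OC(C)(C)Oc1cc(OCc2ccccc2)ccc1Br | intermediate
11 | {4-(benzyloxy)-2-[(2-pivaloyloxypropan-2-yl)oxy]phenyl}lithium | [Li]c1ccc(OCc2ccccc2)cc1OC(C)(C)OC(=O)C(C)(C)C | intermediate
12 | {4-(benzyloxy)-2-[(2-pivaloyloxypropan-2-yl)oxy]phenyl}magnesium bromide | Br[Mg]c1ccc(OCc2ccccc2)cc1OC(C)(C)OC(=O)C(C)(C)C | intermediate
13 | racemic 5-(benzyloxy)-2-{4-(benzyloxy)-2-[(2-pivaloyloxypropan-2-yl)oxy]phenyl}-3-ethenyl-7-methoxy-4-(trimethylsilyloxy)-2H-chromene | COc1cc(OCc2ccccc2)c2c(c1)OC(c1ccc(OCc3ccccc3)cc1OC(C)(C)OC(=O)C(C)(C)C)C(C=C)=C2O[Si](C)(C)C | intermediate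
14 | racemic 5-(benzyloxy)-7-methoxyflavanone whose C3 carries an exocyclic (E)-C=CH–CH2–C(CH3)2–O chain closed onto C2' of the 4'-(benzyloxy) ring B (2,3-dihydro isomer of 15) | COc1cc(OCc2ccccc2)c2c(c1)OC1/C(=C\CC(C)(C)Oc3cc(OCc4ccccc4)ccc31)C2=O | intermediate
15 | 5,4'-di-O-benzylcyclointegrin | COc1cc(OCc2ccccc2)c2c(=O)c3c(oc2c1)-c1ccc(OCc2ccccc2)cc1OC(C)(C)CC3 | intermediate
16 | cyclointegrin | COc1cc(O)c2c(=O)c3c(oc2c1)-c1ccc(O)cc1OC(C)(C)CC3 | target

**Step count and risks**
Total step count: 10. Longest linear sequence: 7 steps (6 → 7 → 8 → 9 → 10 → 14 → 15 → 16).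

Steps most likely to fail:

1. Step 8 (bears the label "Proposed new method:"). What may go wrong: ionisation of the acyloxy ketal while aryl metal is still present, 1,2-addition to the carbonyl, loss of the silyl group from 13 before ring closure, or alkylation between molecules instead of closure of the eight-membered ring. The fallback uses known chemistry and closes the oxocine last, at the C–O bond. It sets out from 4 and comes back to the route at 16.
   - Stille coupling of 4 with tributyl(3-methylbut-2-en-1-yl)stannane (Pd(PPh3)4, DMF, 80 °C) would give 5-(benzyloxy)-7-methoxy-3-(3-methylbut-2-en-1-yl)-4H-chromen-4-one F1.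
   - Dibenzylation of commercial 4-bromoresorcinol (BnBr, K2CO3, DMF) would give 1-bromo-2,4-bis(benzyloxy)benzene F2, and Mg in THF would turn it into [2,4-bis(benzyloxy)phenyl]magnesium bromide F3.
   - Copper-catalysed 1,4-addition of F3 to F1 (CuBr·SMe2, TMSCl, THF, −78 °C) would give 2-[2,4-bis(benzyloxy)phenyl]-5-(benzyloxy)-7-methoxy-3-(3-methylbut-2-en-1-yl)-4-(trimethylsilyloxy)-2H-chromene F4.
   - Saegusa–Ito oxidation (Pd(OAc)2, MeCN) would turn F4 into 5,2',4'-tris(benzyloxy)-7-methoxy-3-(3-methylbut-2-en-1-yl)flavone F5.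
   - Debenzylation with BCl3 and pentamethylbenzene (CH2Cl2, −78 °C) would give 5,2',4'-trihydroxy-7-methoxy-3-(3-methylbut-2-en-1-yl)flavone F6.
   - Acid (TsOH, toluene, 60 °C) would add the 2'-hydroxyl to the prenyl double bond in the Markovnikov sense and close the oxocine to give 16.

2. Step 7. What may go wrong: reversal of the addition with loss of pivalic acid on isolation, or acid-induced oligomerisation of the enol ether. The fallback builds the acyloxy ketal by oxidative decarboxylation instead. It sets out from 8 and comes back at 10.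
   - Methanolysis of 8 (K2CO3, MeOH) would give 5-(benzyloxy)-2-bromophenol F7.
   - Alkylation with ethyl 2-bromo-2-methylpropanoate (Cs2CO3, DMF, 60 °C) would give ethyl 2-[5-(benzyloxy)-2-bromophenoxy]-2-methylpropanoate F8.
   - Saponification (LiOH, THF/H2O) would give 2-[5-(benzyloxy)-2-bromophenoxy]-2-methylpropanoic acid F9.
   - Oxidative decarboxylation with Pb(OAc)4 in the presence of excess pivalic acid (benzene, 80 °C) would trap the oxocarbenium ion as the pivalate 10.

3. Step 9. What may go wrong: incomplete migration of the double bond, or acid-induced opening of the tertiary alkyl aryl ether under the rhodium chloride conditions. The fallback replaces the isomerisation by reduction and dehydrogenation. It sets out from 14 and comes back at 15.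
   - Conjugate reduction of 14 with [CuH(PPh3)]6 (toluene, rt) would give the saturated 3-alkyl flavanone F10, the 2,3-dihydro derivative of 15, as a mixture of diastereomers.
   - Dehydrogenation with DDQ (dioxane, 100 °C), as used for flavanone to flavone oxidation, would give 15.

Further compounds
F1 | step 8 | 5-(benzyloxy)-7-methoxy-3-(3-methylbut-2-en-1-yl)-4H-chromen-4-one | COc1cc(OCc2ccccc2)c2c(=O)c(CC=C(C)C)coc2c1
F2 | step 8 | 1-bromo-2,4-bis(benzyloxy)benzene | Brc1ccc(OCc2ccccc2)cc1OCc1ccccc1
F3 | step 8 | [2,4-bis(benzyloxy)phenyl]magnesium bromide | Br[Mg]c1ccc(OCc2ccccc2)cc1OCc1ccccc1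
F4 | step 8 | 2-[2,4-bis(benzyloxy)phenyl]-5-(benzyloxy)-7-methoxy-3-(3-methylbut-2-en-1-yl)-4-(trimethylsilyloxy)-2H-chromene | COc1cc(OCc2ccccc2)c2c(c1)OC(c1ccc(OCc3ccccc3)cc1OCc1ccccc1)C(CC=C(C)C)=C2O[Si](C)(C)C
F5 | step 8 | 5,2',4'-tris(benzyloxy)-7-methoxy-3-(3-methylbut-2-en-1-yl)flavone | COc1cc(OCc2ccccc2)c2c(=O)c(CC=C(C)C)c(-c3ccc(OCc4ccccc4)cc3OCc3ccccc3)oc2c1
F6 | step 8 | 5,2',4'-trihydroxy-7-methoxy-3-(3-methylbut-2-en-1-yl)flavone | COc1cc(O)c2c(=O)c(CC=C(C)C)c(-c3ccc(O)cc3O)oc2c1
F7 | step 7 | 5-(benzyloxy)-2-bromophenol | Oc1cc(OCc2ccccc2)ccc1Br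
F8 | step 7 | ethyl 2-[5-(benzyloxy)-2-bromophenoxy]-2-methylpropanoate | CCOC(=O)C(C)(C)Oc1cc(OCc2ccccc2)ccc1Br
F9 | step 7 | 2-[5-(benzyloxy)-2-bromophenoxy]-2-methylpropanoic acid | OC(=O)C(C)(C)Oc1cc(OCc2ccccc2)ccc1Br
F10 | step 9 | 5-(benzyloxy)-7-methoxyflavanone whose C3 carries a CH2–CH2–C(CH3)2–O chain closed onto C2' of the 4'-(benzyloxy) ring B (mixture of diastereomers) | COc1cc(OCc2ccccc2)c2c(c1)OC1C(CCC(C)(C)Oc3cc(OCc4ccccc4)ccc31)C2=O
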